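Commit to one number for this flask, and read it from the blue run, which is this same charge followed up to 5.00 h.

- blue: substrate 33 mM; acid 0.033 mM; scavenger 1.2 equiv; the very flask that is asked about, followed so far
- flask: substrate 33 mM; acid 0.0330 mM; scavenger 1.20 equiv; time 15 h

- blue (time / h: substrate / %, product / %): 0.500: 87, 6; 1.50: 69, 33; 3.00: 47, 54; 5.00: 26, 71

(readings scatter by 2 percentage points)

- acid is the free proton; pH is minus the decimal logarithm of its molar concentration
- product is meant together with its crystals
- weak acid is meant together with its idle adduct
- solid, in amounts per volume of the solution: crystals
- reactions considered so far: substrate + acid -> weak acid + acid + product; weak acid <-> conjugate base + acid; substrate -> weak acid + product; crystals <-> product; substrate + weak acid <-> idle adduct; weak acid + scavenger -> scavenged by-product; weak acid -> by-product carried off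

* part of the substrate that has reacted at 15 h
* pH of the solution at 15 h

Take the last reading, substrate at 26 % after 5.00 h. If the loss stays in proportion to c(substrate), the half-life reads 2.57 h. The reading at 3.00 h gives 2.75 h, near enough under a scatter of 2 percentage points. Carry this substrate half-life forward. Count 15 h as 5.84 half-lives, which leaves 1.76 % of the substrate, so my own reckoning commits to 98.2 % reacted.

The forecast calls the run “essentially first order in substrate” and gives 98 % reacted and pH 4.4.

The flask gives 97.9 % reacted and pH 4.48.

    substrate + acid → weak acid + acid + product (k = 1.14 /M/s)
    weak acid ⇌ conjugate base + acid, settled at all times (K = 1.00 × 10⁻⁷ M)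
    substrate → weak acid + product (k = 3.34 × 10⁻⁵ /s)
    crystals ⇌ product, rate k4*(cs4 - [product]) while solid is left; crystals form when [product] > cs4 (solubility = 16.0 mM, k = 0.00144 /s)
    substrate + weak acid ⇌ idle adduct, settled at all times (K = 18.0 /M)
    weak acid + scavenger → scavenged by-product (k = 0.0711 /M/s)
    weak acid → by-product carried off (k = 3.18 × 10⁻⁵ /s)

In this flask the acid stands at 107 % of its charge at 1.50 h and 101 % at 15.0 h. Two steps turn substrate into product, with half-lives of 5.1 h (acid as charged) and 5.8 h, which at acid as charged combine to 2.71 h: a pseudo-first-order loss. Now raise the substrate to 56 mM, with the recipe's equivalents held, and carry 2.57 h over unchanged, which again gives 98.2 % reacted at 15.0 h. That neighbouring flask gives 97.9 %, with 2.06 % of its substrate left.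

The data were generated by integration for an exercise; noise was put on by code.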